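If a quick number is wanted for these two flasks, one ratio of two rates is a place to start, and the flasks stand as follows.

    substrate + partner ⇌ single product + by-product (K1 = 0.26, k1 = 4.7 × 10⁻⁴ M⁻¹ s⁻¹)
    substrate + partner → other mono adduct + by-product (k2 = 4.4 × 10⁻⁴ M⁻¹ s⁻¹)
    partner + single product → double product + by-product (k3 = 2.3 × 10⁻⁴ M⁻¹ s⁻¹)
    partner + other mono adduct → double product + by-product (k4 = 9.8 × 10⁻⁵ M⁻¹ s⁻¹)
    partner → decomposition product (k5 = 8.1 × 10⁻⁷ s⁻¹)
    substrate ⇌ dormant form (K6 = 0.73, k6 = 0.0056 s⁻¹)

- west: substrate 0.20 M; partner 0.300 M; time 80 min
- south-west: substrate 0.20 M; partner 0.750 M; time 80 min

1. which of these there is most of at the end, counted by the substrate in it, west (substrate / other mono adduct / double product / single product)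
2. which of these there is most of at the end, counted by the substrate in it, south-west (substrate / other mono adduct / double product / single product)
3. final amount of the leader among these, as a percentage of the substrate charged, in west
4. final amount of the leader among these, as a percentage of the substrate charged, in south-west

The other mono adduct is made at 4.4 × 10⁻⁴ M⁻¹ s⁻¹ times [substrate][partner] and used at 9.8 × 10⁻⁵ M⁻¹ s⁻¹ times [partner][other mono adduct]. Dividing one rate by the other cancels [partner] and time drops out, so made over used equals 4.49 times [substrate]/[other mono adduct]. That constant is the ceiling ratio, a selectivity factor: the value of [other mono adduct]/[substrate] at which this adduct stops growing. On drawing level with the substrate, the adduct is still made 4.49 times faster than used, so this ceiling does not hold it below the substrate.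

The substrate relaxes with its dormant form in 0.870 min, which leaves a free share of 57.8%. With partner held at its charge and the back step dropped, west has an exposure of 0.757. That gives free substrate 27.1% against adduct 25.7%, too close to call. South-west, with exposure 1.89, gives substrate 8.70% against adduct 41.1%, a clear lead of the adduct over the substrate. Both simplifications overstate the loss of substrate, so these substrate figures sit low.

Your forecast names substrate in west at 34% and other mono adduct in south-west at 35%, where “the irreversible other mono adduct accumulates to about 35%”. The reckoning here gives other sizes for these two, 27.1% and 41.1%, and does not reach those leaders: with the back step dropped it puts single product at 27.4% in west and 43.9% in south-west, higher than its figures for substrate and adduct in each flask.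

West ends with substrate in front at 33.9%, and south-west with other mono adduct at 35.1%. The other mono adduct in west stands at 21.5%. In south-west at 80.0 min, [other mono adduct]/[substrate] is 2.00, short of 4.49, and the adduct is made 2.25 times faster than used. At 800 min in south-west that ratio reads 63.6, past the ceiling, and the other mono adduct has come down to 14.9%.

(The rate constants were chosen freely.)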